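## The problem

The target **27** is a (2S)-flavan. Its ring A (C4a, C5–C8, C8a) is a phloroglucinol whose three oxygens all differ: O1 of the pyran ring on C8a, a free hydroxyl on C7 and a methyl ether on C5. The remaining substituted position, C8, is bonded to C2' of a benzofuran, so the C8–C2' bond lies between two oxygen-bearing carbons and is a doubly ortho-substituted aryl–heteroaryl bond. The benzene ring of the benzofuran is a second C-methylphloroglucinol with three unlike oxygens (furan O1', 4'-OMe, 6'-OH). Decorating a finished 5,7-dioxygenated flavan would have to tell C8 from C6 and O7 from O5, which substitution chemistry does poorly. The only stereocentre is C2, a benzylic ether carbon remote from everything else. Nothing in the molecule can control it, so it must come from the chiral pool and be carried through without ionising the benzylic C–O bond. The free phenols, the benzofuran C2'=C3' bond and the benzylic O1–C2 bond rule out strong acid, oxidants and forcing reduction late in the route. The enabling feature is the sequence C7(OH)–C8(C2')–C8a(O) in ring A. A ketene carbonyl carbon and the two carbons of a heteroaryl-substituted ynol silyl ether deliver exactly this array, while C4a (alkyl), C5 (OMe) and C6 (H) map onto C2, C3 and C4 of a 2-alkyl-3-methoxycyclobutenone.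

## Retrosynthesis

**27 from 26.** The last cut is the O6'–benzyl bond. The 6'-oxygen needs a group that survives organolithium reagents and heating at about 110 °C and leaves under neutral conditions. A benzyl ether does this, and benzyl ether **26** is one hydrogenolysis from **27**.

**26 from 25 and 24.** The O1–C2 bond is cut next. Acid-mediated closure onto a benzylic cation would racemise C2, and a late asymmetric reduction would need the phenols masked. An intramolecular Mitsunobu etherification of the open-chain diol-alcohol **25** inverts a purchased (R)-carbinol cleanly to (2S). Only the C8a hydroxyl is ortho to the side chain, so the ring closure is unambiguous. **25** comes from the bis-silyl ether **24** with fluoride.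

**24 from 19 and 11.** Ring A is taken apart at C7–C8, C8a–C4a and C6–C7. Compared with coupling at C8 of a preformed arene, this cut brings the hindered C8–C2' bond in on the alkyne and gives each ring A oxygen its own origin: the ketene carbonyl (O7, free), the siloxyalkyne (O8a, silylated) and an enol ether (O5, methylated). The precursors are cyclobutenone **19** and siloxyalkyne **11**. The forward reaction needs only heat, and the [2+2] step must join the benzofuranyl-bearing alkyne carbon to the ketene carbonyl carbon.

**19 from 17, 14 and 15.** The four-membered ring is cut at C1–C2 and C3–C4, a [2+2] cycloaddition of dichloroketene to ynol ether **17** followed by dechlorination of **18**. The polarity of the ynol ether fixes the 2-alkyl-3-methoxy pattern. **17** is cut at its C(sp)–C(sp3) bond into iodide **14** and sodium methoxyacetylide **16**, made in the flask from acetal **15**. **14** comes from commercial (R)-chloro alcohol **12** through silyl ether **13**, so the stereocentre is bought.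

**11 from 8.** The alkyne is cut between its two carbons. Ester **8** is homologated by one carbon from CH2Br2 to ynolate **10** (through ketone **9**) and silylated on oxygen. This takes one step from a stable ester, whereas a terminal alkyne would need three more.

**8 from 7, 4, 5, 3 and 1.** The furan C2'–C3' bond is cut (aldol condensation of aryloxyacetate **7**). **7** comes from dihydroxy aldehyde **4** by etherification with ethyl bromoacetate **5**, giving **6**, and then methylation. **4** comes from trihydroxy aldehyde **3** by benzylation of the para hydroxyl, and **3** from symmetric 2-methylphloroglucinol **1** by formylation through iminium salt **2**. The symmetry of **1** makes the formylation unambiguous. The only delicate choice is between the two hydroxyls ortho to the formyl group of **4**, which differ in their neighbour (H or CH3).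

## Roads not taken

**Alternative 1:** The cut is the furan C3'–C3a' bond, after an extra carbonyl carbon has tied O7 to C3' as a lactone. A 4-aryloxycoumarin A2 built on the finished (2S)-flavan would be closed with Pd(OAc)2 and AgOAc by twofold C–H coupling to the coumestan A1.
- Merits: the flavan and its stereocentre come from conventional chemistry, no halide or organometallic handle is needed, palladium is catalytic, and A1 and A2 are robust solids. In ease of handling this road is better than the chosen one, which works with an ynol ether, a cyclobutenone and a siloxyalkyne.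
- Weak points: the aryloxy ring of A2 has two ortho C–H bonds, one next to OMe and one next to the silyloxy group, and only the first gives the 4'-OMe/6'-O pattern. The choice rests on a size difference alone.
- A1 also holds one carbon too many. The lactone must be opened and the carboxyl left on C3' removed, which for electron-rich heteroaryl acids usually needs copper and high temperature.
- Hot oxidative conditions with divalent palladium and stoichiometric silver meet two electron-rich arenes and a benzylic ether, and annulating the coumarin onto the flavan still needs C8 told from C6.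
- Comparison: the chosen plan has no excision step, its regiochemistry follows from bond polarity, and the C6/C8 question never arises.

**Alternative 2:** The cuts are C4a–C4, C4–C3 and O1–C2. The acetophenone A4, formaldehyde A5 and styrene A6 would combine through an ortho-quinone methide and a hetero-Diels–Alder reaction to the 8-acetylflavan A3.
- Merits: this is the shortest access to rings A and C, one step from three commodity chemicals. A4 is symmetric, so neither the ring position nor the hydroxyl is in question, and the acetyl group marks C8. In step economy up to the flavan it is clearly better than the chosen plan.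
- Weak points: the thermal cycloaddition gives racemic A3. A6 is an unactivated alkene with no handle for a chiral catalyst, so C2 would need resolution.
- The acetyl group of A3, hindered and chelated between O1 and the C7 hydroxyl, must then become a fully substituted 2-benzofuranyl group. α-Arylation with a pentasubstituted ortho-halophenol and cyclodehydration moves the regiochemical problem of the second arene to a harder place, and the phenacyl ether route gives the 3-aryl isomer.
- Comparison: the chosen plan sets a purchased stereocentre and a benzofuran that arrives complete against the brevity of this road.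

**Alternative 3:** The cut is the furan C2'=C3' bond. Ester A8, from flavan-8-carboxylic acid A9 and salicylaldehyde A10, would be closed by TiCl3 and zinc in a reductive aldehyde–ester coupling to the bis(benzyl) ether A7.
- Merits: the fragments are joined by an ester bond, the carbonyl coupling is an established benzofuran synthesis, the ring closes late, and all intermediates are bench-stable. In convergence and handling it equals or betters the chosen plan.
- Weak points: A9 needs carboxylation at C8 in preference to C6 with O5 and O7 already differentiated, which is the ring A problem unsolved.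
- A10 has the same salicylaldehyde pattern whose regiocontrol is the least secure part of the chosen route, so nothing is gained there.
- The ester carbonyl of A8 is a 2,6-dioxygenated benzoate. Both its formation and its coupling are hindered, and pinacol coupling or reduction of the aldehyde can compete under excess low-valent titanium.
- Comparison: the chosen plan builds ring A with its substituent pattern in one step.

Key step: step 10

Assumption: flavan numbering (O1, C2–C4, C4a, C5–C8, C8a) is used for the chroman and primed numbers for the benzofuran; compounds 1, 5, 12 and 15 and all reagents are taken to be commercial.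

## Route

Step 1
Reactants: 1 2-methylbenzene-1,3,5-triol (2-methylphloroglucinol)
Product: 3 2,4,6-trihydroxy-3-methylbenzaldehyde, via iminium chloride 2 (not isolated)
Conditions: POCl3, DMF, EtOAc, 0 °C to rt; then H2O, 60 °C
Reagents that add atoms: N,N-dimethylformamide CN(C)C=O; water O
Why: Vilsmeier–Haack formylation; the two free ring positions of 1 are equivalent by symmetry, so one aldehyde should form on hydrolysis of iminium salt 2, whose electron-poor group discourages a second formylation.

Step 2
Reactants: 3 2,4,6-trihydroxy-3-methylbenzaldehyde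
Product: 4 4-(benzyloxy)-2,6-dihydroxy-3-methylbenzaldehyde
Conditions: BnBr (1.0 equiv), KHCO3, DMF, rt to 40 °C
Reagents that add atoms: benzyl bromide BrCc1ccccc1
Why: Williamson etherification with one equivalent of electrophile and a weak base; the hydroxyl para to the formyl group is the most acidic and is not held in a hydrogen bond to the carbonyl, the usual selectivity of 2,4-di- and 2,4,6-trihydroxyaryl carbonyl compounds.

Step 3
Reactants: 4 4-(benzyloxy)-2,6-dihydroxy-3-methylbenzaldehyde; 5 ethyl bromoacetate
Product: 7 ethyl 2-[5-(benzyloxy)-2-formyl-3-methoxy-4-methylphenoxy]acetate, via hydroxy aryloxyacetate 6 (not isolated)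
Conditions: K2CO3, DMF, 0 °C to rt; then MeI, K2CO3, 45 °C
Reagents that add atoms: iodomethane CI
Why: Two Williamson etherifications in one flask; of the two hydroxyls ortho to the formyl group, O6 of 4 (next to H) is less hindered and more acidic than O2, which the C-methyl group buttresses into the carbonyl hydrogen bond, so the bromoacetate should go to O6 and the slower methylation of the chelated O2 follows with excess MeI, the pattern known from partial alkylation of C-methylphloroglucinol acyl compounds.

Step 4
Reactants: 7 ethyl 2-[5-(benzyloxy)-2-formyl-3-methoxy-4-methylphenoxy]acetate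
Product: 8 ethyl 6-(benzyloxy)-4-methoxy-5-methyl-1-benzofuran-2-carboxylate
Conditions: DBU, DMF, 100 °C
Reagents that add atoms: none
Why: Rap–Stoermer-type closure: intramolecular aldol addition of the aryloxyacetate enolate to the formyl group and loss of water aromatise the furan, the standard route to benzofuran-2-carboxylates.

Step 5
Reactants: 8 ethyl 6-(benzyloxy)-4-methoxy-5-methyl-1-benzofuran-2-carboxylate
Product: 11 6-(benzyloxy)-4-methoxy-5-methyl-2-{[tri(propan-2-yl)silyl]oxyethynyl}-1-benzofuran, via dibromomethyl ketone 9 (not isolated), via lithium ynolate 10 (not isolated)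
Conditions: CH2Br2, lithium 2,2,6,6-tetramethylpiperidide, THF, −78 °C; then n-BuLi, −78 to 0 °C; then i-Pr3SiCl, −78 °C to rt
Reagents that add atoms: dibromomethane BrCBr; chlorotri(propan-2-yl)silane CC(C)[Si](Cl)(C(C)C)C(C)C
Why: Kowalski ester homologation stopped at the ynolate: LiCHBr2 adds to the ester to give ketone 9 as its enolate, bromine–lithium exchange and 1,2-shift of the benzofuranyl group give ynolate 10, and the bulky chlorosilane silylates oxygen and not carbon, the known preparation of triisopropylsiloxyalkynes.

Step 6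
Reactants: 12 (1R)-3-chloro-1-phenylpropan-1-ol
Product: 13 tert-butyl[(1R)-3-chloro-1-phenylpropoxy]dimethylsilane
Conditions: t-BuMe2SiCl, imidazole, DMF, rt
Reagents that add atoms: tert-butylchlorodimethylsilane CC(C)(C)[Si](C)(C)Cl
Why: Standard silyl ether formation at oxygen; the carbinol stereocentre is not touched.

Step 7
Reactants: 13 tert-butyl[(1R)-3-chloro-1-phenylpropoxy]dimethylsilane
Product: 14 tert-butyl[(1R)-3-iodo-1-phenylpropoxy]dimethylsilane
Conditions: NaI, butan-2-one, reflux
Reagents that add atoms: sodium iodide [Na+].[I-]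
Why: Finkelstein exchange at the primary carbon, driven by precipitation of NaCl; the stereocentre is two carbons away.

Step 8
Reactants: 15 2-chloro-1,1-dimethoxyethane (chloroacetaldehyde dimethyl acetal); 14 tert-butyl[(1R)-3-iodo-1-phenylpropoxy]dimethylsilane
Product: 17 tert-butyl{[(1R)-5-methoxy-1-phenylpent-4-yn-1-yl]oxy}dimethylsilane, via sodium methoxyacetylide 16 (not isolated)
Conditions: NaNH2 (3 equiv), liq. NH3, −33 °C; then 14 in THF, −33 °C; NH4Cl
Reagents that add atoms: none
Why: Double elimination and deprotonation of 15 by NaNH2 give acetylide 16 (the known entry to methoxyacetylene), which the primary iodide alkylates in an SN2 step, as in the classical synthesis of 1-alkoxy-1-alkynes.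

Step 9
Reactants: 17 tert-butyl{[(1R)-5-methoxy-1-phenylpent-4-yn-1-yl]oxy}dimethylsilane
Product: 19 2-[(3R)-3-{[tert-butyl(dimethyl)silyl]oxy}-3-phenylpropyl]-3-methoxycyclobut-2-en-1-one, via dichlorocyclobutenone 18 (not isolated)
Conditions: Cl3CCOCl, Zn–Cu couple, Et2O/DME, rt; filtration; then Zn, AcOH, TMEDA, MeOH, 0 °C to rt
Reagents that add atoms: trichloroacetyl chloride ClC(Cl)(Cl)C(Cl)=O
Why: [2+2] cycloaddition of dichloroketene to the ynol ether joins the ketene carbonyl carbon to the nucleophilic alkyl-bearing alkyne carbon and gives 18; buffered zinc reduction removes both chlorines as known for 4,4-dichlorocyclobutenones, and methanol makes any exchange at the vinylogous ester degenerate.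

Step 10
Reactants: 19 2-[(3R)-3-{[tert-butyl(dimethyl)silyl]oxy}-3-phenylpropyl]-3-methoxycyclobut-2-en-1-one; 11 6-(benzyloxy)-4-methoxy-5-methyl-2-{[tri(propan-2-yl)silyl]oxyethynyl}-1-benzofuran
Product: 24 2-[6-(benzyloxy)-4-methoxy-5-methyl-1-benzofuran-2-yl]-4-[(3R)-3-{[tert-butyl(dimethyl)silyl]oxy}-3-phenylpropyl]-5-methoxy-3-{[tri(propan-2-yl)silyl]oxy}phenol, via vinylketene 20 (not isolated), via vinylcyclobutenone 21 (not isolated), via dienylketene 22 (not isolated), via cyclohexadienone 23 (not isolated)
Conditions: toluene (degassed), 80 °C then 110 °C, sealed vessel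
Reagents that add atoms: none
Why: Danheiser benzannulation: heat opens 19 by a four-electron electrocyclic reaction to vinylketene 20. The ketene C=C bond adds the electron-rich alkyne 11 in a [2+2] step in which the nucleophilic benzofuranyl-bearing carbon bonds to the ketene carbonyl carbon (C7–C8) and the siloxy carbon to the ketene α-carbon (C8a–C4a), giving 21. Reversible four-electron opening of 21 gives dienylketene 22, and because the opening is reversible the material funnels through the isomer in which the methoxyvinyl group is cis to the ketene. Six-electron electrocyclisation of 22 forms C6–C7 and closes ring A as cyclohexadienone 23, which tautomerises to phenol 24. The closest known reaction is the benzannulation of cyclobutenones with triisopropylsiloxyalkynes to resorcinol monosilyl ethers. No stereocentre is formed and the (R)-carbinol is a spectator. The selectivity needed is the regiochemistry of the [2+2] step, which the oxygen-donor polarisation of the siloxyalkyne and the electrophilic ketene carbonyl carbon secure. The silyl group stays on the alkyne oxygen, so O7 is free and O8a is silylated, and the CH2 of 19 becomes C6–H.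

Step 11
Reactants: 24 2-[6-(benzyloxy)-4-methoxy-5-methyl-1-benzofuran-2-yl]-4-[(3R)-3-{[tert-butyl(dimethyl)silyl]oxy}-3-phenylpropyl]-5-methoxy-3-{[tri(propan-2-yl)silyl]oxy}phenol
Product: 25 2-[6-(benzyloxy)-4-methoxy-5-methyl-1-benzofuran-2-yl]-4-[(3R)-3-hydroxy-3-phenylpropyl]-5-methoxybenzene-1,3-diol
Conditions: Bu4NF, THF, 0 °C to rt
Reagents that add atoms: none
Why: Fluoride cleaves the aryl triisopropylsilyl ether and the secondary tert-butyldimethylsilyl ether; no bond to the stereocentre is broken.

Step 12
Reactants: 25 2-[6-(benzyloxy)-4-methoxy-5-methyl-1-benzofuran-2-yl]-4-[(3R)-3-hydroxy-3-phenylpropyl]-5-methoxybenzene-1,3-diol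
Product: 26 (2S)-8-[6-(benzyloxy)-4-methoxy-5-methyl-1-benzofuran-2-yl]-5-methoxy-2-phenyl-3,4-dihydro-2H-chromen-7-ol
Conditions: PPh3, DIAD, THF (high dilution), 0 °C to rt
Reagents that add atoms: none
Why: Intramolecular Mitsunobu etherification: the C8a phenol displaces the alkoxyphosphonium ion of the benzylic alcohol in a 6-exo-tet SN2 step with inversion, turning (R) into (2S); the C7 hydroxyl is para to the side chain and cannot reach, and an unsubstituted phenyl group gives little tendency to ionise.

Step 13
Reactants: 26 (2S)-8-[6-(benzyloxy)-4-methoxy-5-methyl-1-benzofuran-2-yl]-5-methoxy-2-phenyl-3,4-dihydro-2H-chromen-7-ol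
Product: 27 (2S)-8-(6-hydroxy-4-methoxy-5-methyl-1-benzofuran-2-yl)-5-methoxy-2-phenyl-3,4-dihydro-2H-chromen-7-ol
Conditions: H2 (1 atm), 10% Pd/C, EtOAc, rt
Reagents that add atoms: none
Why: Hydrogenolysis of the aryl benzyl ether under neutral conditions at ambient pressure; the cyclic benzylic ether O1–C2 and the benzofuran double bond react much more slowly than an O-benzyl group.

## Compound list

1 | 2-methylbenzene-1,3,5-triol (2-methylphloroglucinol) | Cc1c(O)cc(O)cc1O | starting material
2 | N-[(2,4,6-trihydroxy-3-methylphenyl)methylidene]-N-methylmethanaminium chloride (not isolated) | C[N+](C)=Cc1c(O)cc(O)c(C)c1O.[Cl-] | intermediate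
3 | 2,4,6-trihydroxy-3-methylbenzaldehyde | O=Cc1c(O)cc(O)c(C)c1O | intermediate
4 | 4-(benzyloxy)-2,6-dihydroxy-3-methylbenzaldehyde | O=Cc1c(O)cc(OCc2ccccc2)c(C)c1O | intermediate
5 | ethyl bromoacetate | CCOC(=O)CBr | starting material
6 | ethyl 2-[5-(benzyloxy)-2-formyl-3-hydroxy-4-methylphenoxy]acetate (not isolated) | CCOC(=O)COc1cc(OCc2ccccc2)c(C)c(O)c1C=O | intermediate
7 | ethyl 2-[5-(benzyloxy)-2-formyl-3-methoxy-4-methylphenoxy]acetate | CCOC(=O)COc1cc(OCc2ccccc2)c(C)c(OC)c1C=O | intermediate
8 | ethyl 6-(benzyloxy)-4-methoxy-5-methyl-1-benzofuran-2-carboxylate | CCOC(=O)c1cc2c(OC)c(C)c(OCc3ccccc3)cc2o1 | intermediate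
9 | 1-[6-(benzyloxy)-4-methoxy-5-methyl-1-benzofuran-2-yl]-2,2-dibromoethan-1-one (present as its lithium enolate; not isolated) | O=C(C(Br)Br)c1cc2c(OC)c(C)c(OCc3ccccc3)cc2o1 | intermediate
10 | lithium 2-[6-(benzyloxy)-4-methoxy-5-methyl-1-benzofuran-2-yl]ethyn-1-olate (not isolated) | [Li+].[O-]C#Cc1cc2c(OC)c(C)c(OCc3ccccc3)cc2o1 | intermediate
11 | 6-(benzyloxy)-4-methoxy-5-methyl-2-{[tri(propan-2-yl)silyl]oxyethynyl}-1-benzofuran | CC(C)[Si](OC#Cc1cc2c(OC)c(C)c(OCc3ccccc3)cc2o1)(C(C)C)C(C)C | intermediate
12 | (1R)-3-chloro-1-phenylpropan-1-ol | ClCC[C@H](c1ccccc1)O | starting material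
13 | tert-butyl[(1R)-3-chloro-1-phenylpropoxy]dimethylsilane | ClCC[C@H](c1ccccc1)O[Si](C)(C)C(C)(C)C | intermediate
14 | tert-butyl[(1R)-3-iodo-1-phenylpropoxy]dimethylsilane | ICC[C@H](c1ccccc1)O[Si](C)(C)C(C)(C)C | intermediate
15 | 2-chloro-1,1-dimethoxyethane (chloroacetaldehyde dimethyl acetal) | COC(CCl)OC | starting material
16 | sodium methoxyacetylide (not isolated) | [Na+].[C-]#COC | intermediate
17 | tert-butyl{[(1R)-5-methoxy-1-phenylpent-4-yn-1-yl]oxy}dimethylsilane | COC#CCC[C@H](c1ccccc1)O[Si](C)(C)C(C)(C)C | intermediate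
18 | 2-[(3R)-3-{[tert-butyl(dimethyl)silyl]oxy}-3-phenylpropyl]-4,4-dichloro-3-methoxycyclobut-2-en-1-one (not isolated) | COC1=C(CC[C@H](c2ccccc2)O[Si](C)(C)C(C)(C)C)C(=O)C1(Cl)Cl | intermediate
19 | 2-[(3R)-3-{[tert-butyl(dimethyl)silyl]oxy}-3-phenylpropyl]-3-methoxycyclobut-2-en-1-one | COC1=C(CC[C@H](c2ccccc2)O[Si](C)(C)C(C)(C)C)C(=O)C1 | intermediate
20 | (5R)-5-{[tert-butyl(dimethyl)silyl]oxy}-2-(1-methoxyethenyl)-5-phenylpent-1-en-1-one (vinylketene; not isolated) | O=C=C(CC[C@H](c1ccccc1)O[Si](C)(C)C(C)(C)C)C(OC)=C | intermediate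
21 | 2-[6-(benzyloxy)-4-methoxy-5-methyl-1-benzofuran-2-yl]-4-[(3R)-3-{[tert-butyl(dimethyl)silyl]oxy}-3-phenylpropyl]-4-(1-methoxyethenyl)-3-{[tri(propan-2-yl)silyl]oxy}cyclobut-2-en-1-one (both configurations at C4; not isolated) | O=C1C(c2cc3c(OC)c(C)c(OCc4ccccc4)cc3o2)=C(O[Si](C(C)C)(C(C)C)C(C)C)C1(CC[C@H](c1ccccc1)O[Si](C)(C)C(C)(C)C)C(OC)=C | intermediate
22 | (7R)-2-[6-(benzyloxy)-4-methoxy-5-methyl-1-benzofuran-2-yl]-7-{[tert-butyl(dimethyl)silyl]oxy}-4-(1-methoxyethenyl)-7-phenyl-3-{[tri(propan-2-yl)silyl]oxy}hepta-1,3-dien-1-one (isomer with ketene and methoxyvinyl cis; not isolated) | O=C=C(c1cc2c(OC)c(C)c(OCc3ccccc3)cc2o1)/C(O[Si](C(C)C)(C(C)C)C(C)C)=C(/CC[C@H](c1ccccc1)O[Si](C)(C)C(C)(C)C)C(OC)=C | intermediate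
23 | 2-[6-(benzyloxy)-4-methoxy-5-methyl-1-benzofuran-2-yl]-4-[(3R)-3-{[tert-butyl(dimethyl)silyl]oxy}-3-phenylpropyl]-5-methoxy-3-{[tri(propan-2-yl)silyl]oxy}cyclohexa-2,4-dien-1-one (not isolated) | O=C1CC(OC)=C(CC[C@H](c2ccccc2)O[Si](C)(C)C(C)(C)C)C(O[Si](C(C)C)(C(C)C)C(C)C)=C1c1cc2c(OC)c(C)c(OCc3ccccc3)cc2o1 | intermediate
24 | 2-[6-(benzyloxy)-4-methoxy-5-methyl-1-benzofuran-2-yl]-4-[(3R)-3-{[tert-butyl(dimethyl)silyl]oxy}-3-phenylpropyl]-5-methoxy-3-{[tri(propan-2-yl)silyl]oxy}phenol | COc1cc(O)c(-c2cc3c(OC)c(C)c(OCc4ccccc4)cc3o2)c(O[Si](C(C)C)(C(C)C)C(C)C)c1CC[C@H](c1ccccc1)O[Si](C)(C)C(C)(C)C | intermediate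
25 | 2-[6-(benzyloxy)-4-methoxy-5-methyl-1-benzofuran-2-yl]-4-[(3R)-3-hydroxy-3-phenylpropyl]-5-methoxybenzene-1,3-diol | COc1cc(O)c(-c2cc3c(OC)c(C)c(OCc4ccccc4)cc3o2)c(O)c1CC[C@H](c1ccccc1)O | intermediate
26 | (2S)-8-[6-(benzyloxy)-4-methoxy-5-methyl-1-benzofuran-2-yl]-5-methoxy-2-phenyl-3,4-dihydro-2H-chromen-7-ol | COc1cc(O)c(-c2cc3c(OC)c(C)c(OCc4ccccc4)cc3o2)c2c1CC[C@@H](c1ccccc1)O2 | intermediate
27 | (2S)-8-(6-hydroxy-4-methoxy-5-methyl-1-benzofuran-2-yl)-5-methoxy-2-phenyl-3,4-dihydro-2H-chromen-7-ol | COc1cc(O)c(-c2cc3c(OC)c(C)c(O)cc3o2)c2c1CC[C@@H](c1ccccc1)O2 | target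

## Step count and risks

Total: 13 steps. Longest linear sequence: 9 steps (steps 1–5, then 10–13, from 1). The second branch (steps 6–9) joins at step 10.

**Step 10 (key step).** The 3-methoxy group makes 19 a push–pull vinylogous ester, so the four-electron ring opening may need a temperature at which the siloxyalkyne isomerises by silyl shift, or at which the vinylketene dimerises or acylates the product phenol. The fallback makes the same vinylketene at ambient temperature by 1,4-dehydrochlorination. It sets out from iodide 14 and returns at 24.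
- Alkylation of the sodium enolate of methyl acetoacetate with 14 (NaH, THF/DMF) would give methyl (5R)-2-acetyl-5-{[tert-butyl(dimethyl)silyl]oxy}-5-phenylpentanoate F1.
- O-Methylation of its potassium enolate (KN(SiMe3)2, Me2SO4, DMPU/THF) would give methyl 2-[(3R)-3-{[tert-butyl(dimethyl)silyl]oxy}-3-phenylpropyl]-3-methoxybut-2-enoate F2.
- Anhydrous ester cleavage with KOSiMe3 in THF would give 2-[(3R)-3-{[tert-butyl(dimethyl)silyl]oxy}-3-phenylpropyl]-3-methoxybut-2-enoic acid F3.
- 1-Chloro-N,N,2-trimethylprop-1-en-1-amine would convert it under neutral conditions into 2-[(3R)-3-{[tert-butyl(dimethyl)silyl]oxy}-3-phenylpropyl]-3-methoxybut-2-enoyl chloride F4.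
- Et3N with 11 in toluene (rt, then 80 °C) would remove a γ-proton and chloride to give vinylketene 20, which continues through 21, 22 and 23 to 24.

**Step 3.** The bromoacetate may go to the wrong ortho hydroxyl or to both, since the two differ only in their neighbour. The fallback widens the steric difference with a bulky silyl group and fixes the regiochemistry before any carbon is attached. It sets out from 4 and returns at 7.
- i-Pr3SiCl and imidazole in DMF should silylate only the hydroxyl next to hydrogen and give 4-(benzyloxy)-2-hydroxy-3-methyl-6-{[tri(propan-2-yl)silyl]oxy}benzaldehyde F5.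
- Mitsunobu methylation of the chelated hydroxyl (MeOH, PPh3, DIAD) would give 4-(benzyloxy)-2-methoxy-3-methyl-6-{[tri(propan-2-yl)silyl]oxy}benzaldehyde F6.
- Bu4NF would free 4-(benzyloxy)-6-hydroxy-2-methoxy-3-methylbenzaldehyde F7, whose only hydroxyl is alkylated with 5 (K2CO3, DMF) to give 7.

**Step 5.** Lithiation at benzofuran C3 or at the benzylic ether by excess n-BuLi, incomplete rearrangement of the carbenoid, or C-silylation may erode the ynolate route. The fallback makes the ynolate by oxidation of an acetylide. It sets out from 8 and returns at 11.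
- LiAlH4 would give [6-(benzyloxy)-4-methoxy-5-methyl-1-benzofuran-2-yl]methanol F8.
- MnO2 would give 6-(benzyloxy)-4-methoxy-5-methyl-1-benzofuran-2-carbaldehyde F9.
- Dimethyl (1-diazo-2-oxopropyl)phosphonate with K2CO3 in MeOH would give 6-(benzyloxy)-2-ethynyl-4-methoxy-5-methyl-1-benzofuran F10.
- Deprotonation with LiN(SiMe3)2 and oxygen transfer from lithium tert-butyl peroxide would give ynolate 10, and i-Pr3SiOSO2CF3 would then give 11.

**Step 9.** The chloride of 18 is vinylogous to an acid chloride and may be lost by solvolysis before reduction, or the reduction may go too far. The fallback avoids the chlorines. It sets out from 17 and returns at 19: ketene itself, generated by pyrolysis of acetone and passed into 17 in CH2Cl2 at 0 °C, would add with the same regiochemistry and give 19 directly.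

**Step 12.** Intermolecular etherification through the free C7 phenol, or elimination of the activated benzylic alcohol, may compete with ring closure. The fallback masks the spectator phenol first. It sets out from 24 and returns at 27.
- BnBr and K2CO3 in DMF would give the 7-O-benzyl ether of 24 F11.
- Bu4NF would give the mono-phenol alcohol, 2-[6-(benzyloxy)-4-methoxy-5-methyl-1-benzofuran-2-yl]-3-(benzyloxy)-6-[(3R)-3-hydroxy-3-phenylpropyl]-5-methoxyphenol F12.
- Mitsunobu closure (PPh3, DIAD) would give the (2S)-bis(benzyl) ether of the target F13, and hydrogenolysis over Pd/C would remove both benzyl groups to give 27.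

Further compounds

F1 | step 10 | methyl (5R)-2-acetyl-5-{[tert-butyl(dimethyl)silyl]oxy}-5-phenylpentanoate (both configurations at C2) | COC(=O)C(CC[C@H](c1ccccc1)O[Si](C)(C)C(C)(C)C)C(C)=O
F2 | step 10 | methyl 2-[(3R)-3-{[tert-butyl(dimethyl)silyl]oxy}-3-phenylpropyl]-3-methoxybut-2-enoate (E/Z mixture) | COC(=O)C(CC[C@H](c1ccccc1)O[Si](C)(C)C(C)(C)C)=C(C)OC
F3 | step 10 | 2-[(3R)-3-{[tert-butyl(dimethyl)silyl]oxy}-3-phenylpropyl]-3-methoxybut-2-enoic acid (E/Z mixture) | OC(=O)C(CC[C@H](c1ccccc1)O[Si](C)(C)C(C)(C)C)=C(C)OC
F4 | step 10 | 2-[(3R)-3-{[tert-butyl(dimethyl)silyl]oxy}-3-phenylpropyl]-3-methoxybut-2-enoyl chloride (E/Z mixture) | ClC(=O)C(CC[C@H](c1ccccc1)O[Si](C)(C)C(C)(C)C)=C(C)OC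
F5 | step 3 | 4-(benzyloxy)-2-hydroxy-3-methyl-6-{[tri(propan-2-yl)silyl]oxy}benzaldehyde | O=Cc1c(O[Si](C(C)C)(C(C)C)C(C)C)cc(OCc2ccccc2)c(C)c1O
F6 | step 3 | 4-(benzyloxy)-2-methoxy-3-methyl-6-{[tri(propan-2-yl)silyl]oxy}benzaldehyde | O=Cc1c(O[Si](C(C)C)(C(C)C)C(C)C)cc(OCc2ccccc2)c(C)c1OC
F7 | step 3 | 4-(benzyloxy)-6-hydroxy-2-methoxy-3-methylbenzaldehyde | O=Cc1c(O)cc(OCc2ccccc2)c(C)c1OC
F8 | step 5 | [6-(benzyloxy)-4-methoxy-5-methyl-1-benzofuran-2-yl]methanol | OCc1cc2c(OC)c(C)c(OCc3ccccc3)cc2o1
F9 | step 5 | 6-(benzyloxy)-4-methoxy-5-methyl-1-benzofuran-2-carbaldehyde | O=Cc1cc2c(OC)c(C)c(OCc3ccccc3)cc2o1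
F10 | step 5 | 6-(benzyloxy)-2-ethynyl-4-methoxy-5-methyl-1-benzofuran | C#Cc1cc2c(OC)c(C)c(OCc3ccccc3)cc2o1
F0 | step 9 | none | none
F11 | step 12 | 6-(benzyloxy)-2-{6-(benzyloxy)-3-[(3R)-3-{[tert-butyl(dimethyl)silyl]oxy}-3-phenylpropyl]-4-methoxy-2-{[tri(propan-2-yl)silyl]oxy}phenyl}-4-methoxy-5-methyl-1-benzofuran (7-O-benzyl ether of 24) | COc1cc(OCc2ccccc2)c(-c2cc3c(OC)c(C)c(OCc4ccccc4)cc3o2)c(O[Si](C(C)C)(C(C)C)C(C)C)c1CC[C@H](c1ccccc1)O[Si](C)(C)C(C)(C)C
F12 | step 12 | 2-[6-(benzyloxy)-4-methoxy-5-methyl-1-benzofuran-2-yl]-3-(benzyloxy)-6-[(3R)-3-hydroxy-3-phenylpropyl]-5-methoxyphenol | COc1cc(OCc2ccccc2)c(-c2cc3c(OC)c(C)c(OCc4ccccc4)cc3o2)c(O)c1CC[C@H](c1ccccc1)O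
F13 | step 12 | (2S)-7-(benzyloxy)-8-[6-(benzyloxy)-4-methoxy-5-methyl-1-benzofuran-2-yl]-5-methoxy-2-phenyl-3,4-dihydro-2H-chromene | COc1cc(OCc2ccccc2)c(-c2cc3c(OC)c(C)c(OCc4ccccc4)cc3o2)c2c1CC[C@@H](c1ccccc1)O2
A1 | alternative 1 | coumestan (lactone from O7 to C3') with 4'-methoxy, 5'-methyl, 6'-triisopropylsilyloxy groups and the (2S)-flavan ring intact | COc1cc2oc(=O)c3c4c(OC)c(C)c(O[Si](C(C)C)(C(C)C)C(C)C)cc4oc3c2c2c1CC[C@@H](c1ccccc1)O2
A2 | alternative 1 | 4-aryloxycoumarin fused to the (2S)-flavan, aryl = 3-methoxy-4-methyl-5-(triisopropylsilyloxy)phenyl | COc1cc2oc(=O)cc(Oc3cc(O[Si](C(C)C)(C(C)C)C(C)C)c(C)c(OC)c3)c2c2c1CC[C@@H](c1ccccc1)O2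
A3 | alternative 2 | 1-[(2S)-7-hydroxy-5-methoxy-2-phenyl-3,4-dihydro-2H-chromen-8-yl]ethan-1-one | COc1cc(O)c(C(C)=O)c2c1CC[C@@H](c1ccccc1)O2
A4 | alternative 2 | 1-(2,6-dihydroxy-4-methoxyphenyl)ethan-1-one | CC(=O)c1c(O)cc(OC)cc1O
A5 | alternative 2 | formaldehyde | C=O
A6 | alternative 2 | styrene | C=Cc1ccccc1
A7 | alternative 3 | (2S)-7-(benzyloxy)-8-[6-(benzyloxy)-4-methoxy-5-methyl-1-benzofuran-2-yl]-5-methoxy-2-phenyl-3,4-dihydro-2H-chromene | COc1cc(OCc3ccccc3)c(-c3cc4c(OC)c(C)c(OCc5ccccc5)cc4o3)c2c1CC[C@@H](c1ccccc1)O2
A8 | alternative 3 | 5-(benzyloxy)-2-formyl-3-methoxy-4-methylphenyl (2S)-7-(benzyloxy)-5-methoxy-2-phenyl-3,4-dihydro-2H-chromene-8-carboxylate | COc1cc(OCc3ccccc3)c(C(=O)Oc3cc(OCc4ccccc4)c(C)c(OC)c3C=O)c2c1CC[C@@H](c1ccccc1)O2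
A9 | alternative 3 | (2S)-7-(benzyloxy)-5-methoxy-2-phenyl-3,4-dihydro-2H-chromene-8-carboxylic acid | COc1cc(OCc3ccccc3)c(C(O)=O)c2c1CC[C@@H](c1ccccc1)O2
A10 | alternative 3 | 4-(benzyloxy)-6-hydroxy-2-methoxy-3-methylbenzaldehyde | O=Cc1c(O)cc(OCc2ccccc2)c(C)c1OC
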